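**Retrosynthetic overview**

1. Target 25 ⇐ ester 24 ⇐ diene 23 (diimide) ⇐ C6 aldehyde 18 + farnesyl ylide 22 (Wittig). The triene is attached last, after every ozone and acid step.
2. 18 ⇐ 1,2-dioxane 14: its C6–CH2OH becomes C1', and its vinyl group is the masked carboxyl group (ozonolysis, chlorite oxidation).
3. 14 ⇐ hydroperoxy oxirane 13. The only ring, the 1,2-dioxane, is closed by forming O1–C6: the hydroperoxide opens the 2-methyl-2-alkyloxirane at its tertiary carbon with inversion (6-exo). The strategy rests on the fully substituted ring carbon C6 (bonded to O1, CH3, C5 and side-chain C1'), which is taken from the tertiary carbon of (S)-2-methylglycidol.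
4. 13 ⇐ mesylate 9 + 2-methoxyprop-2-yl hydroperoxide 11 (SN2, inversion at C3) ⇐ syn alcohol 8 ((Z)-crotylboration sets C3 and the propanoate C2) ⇐ aldehyde 5 ⇐ (S)-2-methylglycidol 1 + allylmagnesium bromide 3.

Key step: step 8

Remark (numbering): in the discussion the ring atoms are O1, O2, C3 (CH carrying the propanoic acid), C4, C5, C6 (quaternary), and C1' is the side-chain carbon on C6. The names in the compound list use their own lowest locants.

Remark (assumption): diene 23 is carried forward as a mixture of geometric isomers at the new C1'=C2' alkene, because this alkene is saturated in step 15.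

**Route**

Step 1
Reactants: 1 (S)-2-methylglycidol
Product: 2 [(2R)-2-methyloxiran-2-yl]methyl trifluoromethanesulfonate
Conditions: Tf2O, 2,6-lutidine, CH2Cl2, −78 °C; used at once
Reagents that add atoms: trifluoromethanesulfonic anhydride, O=S(=O)(OS(=O)(=O)C(F)(F)F)C(F)(F)F
Why: O-sulfonylation (triflate formation) of the primary alcohol at low temperature with a hindered base leaves the oxirane and its stereocentre untouched; the descriptor changes from S to R only because the CIP order of the two CH2 groups is reversed.

Step 2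
Reactants: 2 [(2R)-2-methyloxiran-2-yl]methyl trifluoromethanesulfonate; 3 allylmagnesium bromide
Product: 4 (2S)-2-(but-3-en-1-yl)-2-methyloxirane
Conditions: CuI (10 mol%), Et2O/THF, −78 → −40 °C; careful concentration (volatile product)
Reagents that add atoms: none
Why: Copper-catalysed Grignard coupling with a primary triflate (SN2 at CH2OTf) is much faster at −78 °C than oxirane opening, so the allyl group replaces the triflate directly and the oxirane keeps its configuration, whereas opening followed by re-closure would give the enantiomer.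

Step 3
Reactants: 4 (2S)-2-(but-3-en-1-yl)-2-methyloxirane
Product: 5 3-[(2S)-2-methyloxiran-2-yl]propanal
Conditions: O3, CH2Cl2, −78 °C; then PPh3, −78 °C → rt
Reagents that add atoms: ozone, [O-][O+]=O
Why: Ozonolysis with reductive work-up cleaves the only alkene to the aldehyde, and the oxirane is inert to ozone and to PPh3 under these conditions.

Step 4
Reactants: 5 3-[(2S)-2-methyloxiran-2-yl]propanal; 6 (Z)-but-2-ene
Product: 8 (3R,4R)-4-methyl-1-[(2S)-2-methyloxiran-2-yl]hex-5-en-3-ol, via (Z)-crotyldiisopinocampheylborane 7 (not isolated)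
Conditions: 6, KOtBu, n-BuLi, THF, −78 → −45 °C; (−)-Ipc2BOMe, −78 °C; BF3·OEt2 (1.0 equiv per boron); then 5, −78 °C; NaBO3·4H2O, THF/H2O, rt
Reagents that add atoms: none
Why: Brown asymmetric crotylboration proceeds through a closed chair transition state in which the (Z)-crotyl geometry gives the 3,4-syn relationship and the Ipc groups derived from (+)-α-pinene direct attack to the Si face of the aldehyde, so 3R and 4R are set under reagent control irrespective of the remote oxirane centre; BF3·OEt2 is limited to one equivalent per boron so that no free Lewis acid meets the oxirane.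

Step 5
Reactants: 8 (3R,4R)-4-methyl-1-[(2S)-2-methyloxiran-2-yl]hex-5-en-3-ol
Product: 9 (3R,4R)-4-methyl-1-[(2S)-2-methyloxiran-2-yl]hex-5-en-3-yl methanesulfonate
Conditions: MsCl, Et3N, CH2Cl2, 0 °C
Reagents that add atoms: methanesulfonyl chloride, CS(=O)(=O)Cl
Why: Mesylation (sulfonate ester formation at oxygen) proceeds with retention at C3 and installs the leaving group for the invertive peroxide transfer.

Step 6
Reactants: 10 2,3-dimethylbut-2-ene
Product: 11 2-methoxyprop-2-yl hydroperoxide
Conditions: O3, CH2Cl2/MeOH, −78 °C; concentration below rt, used as a solution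
Reagents that add atoms: ozone, [O-][O+]=O; methanol, CO
Why: Ozonolysis of a tetrasubstituted alkene in methanol gives acetone and a carbonyl oxide (Criegee intermediate) that is trapped by methanol as the α-methoxy hydroperoxide, a hydroperoxide donor whose ketal is removed later by mild acid.

Step 7
Reactants: 9 (3R,4R)-4-methyl-1-[(2S)-2-methyloxiran-2-yl]hex-5-en-3-yl methanesulfonate; 11 2-methoxyprop-2-yl hydroperoxide
Product: 12 (2S)-2-[(3S,4R)-3-[(2-methoxypropan-2-yl)peroxy]-4-methylhex-5-en-1-yl]-2-methyloxirane
Conditions: CsOH·H2O, DMF, 0 °C → rt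
Reagents that add atoms: none
Why: SN2 alkylation of the caesium peroxide anion, a nucleophile of low basicity enhanced by the α-effect, inverts C3 from R to S and thereby gives the anti relationship between the C3 peroxide and the C4 methyl group; the oxirane is not activated under these basic conditions.

Step 8
Reactants: 12 (2S)-2-[(3S,4R)-3-[(2-methoxypropan-2-yl)peroxy]-4-methylhex-5-en-1-yl]-2-methyloxirane
Product: 14 [(3R,6S)-6-[(2R)-but-3-en-2-yl]-3-methyl-1,2-dioxan-3-yl]methanol, via hydroperoxy oxirane 13 (not isolated)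
Conditions: camphorsulfonic acid (10 mol%), MeOH (2 equiv), CH2Cl2 (0.02 M), 0 °C → rt; Et3N quench
Reagents that add atoms: none
Why: Camphorsulfonic acid first transfers the 2-methoxyprop-2-yl group to methanol (transketalisation), which frees hydroperoxide 13, and then activates the oxirane by protonation, after which the terminal peroxide oxygen attacks the tertiary oxirane carbon from the face opposite the departing oxygen in a borderline SN2 opening. The closest known reaction type is the acid-promoted intramolecular opening of epoxides and oxetanes by hydroperoxides, which gives 1,2-dioxanes and 1,2-dioxolanes. The 1,2-dioxane closes in the 6-exo mode (O1–C6 bond, the breaking oxirane C–O bond lying outside the new ring), and the oxirane CH2 is released as the C6 hydroxymethyl group. C6 is the only new stereocentre and is fixed by the configuration of the (S)-oxirane through inversion, while C3 and the butenyl carbon pass through unchanged. The step needs attack at the tertiary carbon instead of 7-endo attack at CH2, and substitution without a free cation; the higher positive charge at the tertiary carbon, the six-membered transition state and strain release should secure the first, and the tethered nucleophile in a non-ionising solvent at 0 °C with only two equivalents of methanol should secure the second.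

Step 9
Reactants: 14 [(3R,6S)-6-[(2R)-but-3-en-2-yl]-3-methyl-1,2-dioxan-3-yl]methanol
Product: 16 (2S)-2-[(3S,6R)-6-(hydroxymethyl)-6-methyl-1,2-dioxan-3-yl]propanoic acid, via dioxanylpropanal 15 (not isolated)
Conditions: O3, CH2Cl2/MeOH, −78 °C; Me2S, −78 °C → rt; then NaClO2, NaH2PO4, 2-methylbut-2-ene, t-BuOH/H2O, 0 °C → rt
Reagents that add atoms: ozone, [O-][O+]=O; sodium chlorite, [Na+].[O-]Cl=O
Why: Ozonolysis of the monosubstituted alkene followed at once by Pinnick (chlorite) oxidation of the crude aldehyde turns the vinyl group into the carboxyl group; the dialkyl peroxide is inert to ozone, Me2S and buffered chlorite, and the α-stereocentre should not epimerise because the aldehyde is never stored or exposed to base.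

Step 10
Reactants: 16 (2S)-2-[(3S,6R)-6-(hydroxymethyl)-6-methyl-1,2-dioxan-3-yl]propanoic acid
Product: 17 methyl (2S)-2-[(3S,6R)-6-(hydroxymethyl)-6-methyl-1,2-dioxan-3-yl]propanoate
Conditions: TMSCHN2, PhMe/MeOH, 0 °C
Reagents that add atoms: trimethylsilyldiazomethane, C[Si](C)(C)C=[N+]=[N-]
Why: Esterification with TMSCHN2 in methanol methylates only the carboxylic acid under essentially neutral conditions and removes the acidic proton before the ylide step.

Step 11
Reactants: 17 methyl (2S)-2-[(3S,6R)-6-(hydroxymethyl)-6-methyl-1,2-dioxan-3-yl]propanoate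
Product: 18 methyl (2S)-2-[(3S,6R)-6-formyl-6-methyl-1,2-dioxan-3-yl]propanoate
Conditions: Dess–Martin periodinane, NaHCO3, CH2Cl2, 0 °C → rt
Reagents that add atoms: none
Why: Dess–Martin oxidation of the neopentyl-type primary alcohol gives an aldehyde that has no α-hydrogen, so it can neither enolise nor lose the C6 configuration.

Step 12
Reactants: 19 (2E,6E)-farnesol
Product: 20 (2E,6E)-1-bromo-3,7,11-trimethyldodeca-2,6,10-triene
Conditions: PBr3, Et2O, −10 → 0 °C
Reagents that add atoms: phosphorus tribromide, BrP(Br)Br
Why: Bromination of the primary allylic alcohol with PBr3 at low temperature proceeds without allylic transposition or loss of the 2E geometry.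

Step 13
Reactants: 20 (2E,6E)-1-bromo-3,7,11-trimethyldodeca-2,6,10-triene
Product: 21 [(2E,6E)-3,7,11-trimethyldodeca-2,6,10-trien-1-yl]triphenylphosphonium bromide
Conditions: PPh3, toluene, rt, dark
Reagents that add atoms: triphenylphosphine, c1ccc(cc1)P(c1ccccc1)c1ccccc1
Why: Quaternisation of PPh3 by the primary allylic bromide (SN2) gives the crystalline phosphonium salt for the Wittig reaction.

Step 14
Reactants: 18 methyl (2S)-2-[(3S,6R)-6-formyl-6-methyl-1,2-dioxan-3-yl]propanoate; 21 [(2E,6E)-3,7,11-trimethyldodeca-2,6,10-trien-1-yl]triphenylphosphonium bromide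
Product: 23 methyl (2S)-2-[(3S,6R)-6-methyl-6-[(3E,7E)-4,8,12-trimethyltrideca-1,3,7,11-tetraen-1-yl]-1,2-dioxan-3-yl]propanoate (1E/1Z mixture), via farnesylidenetriphenylphosphorane 22 (not isolated)
Conditions: 21 (slight excess), NaN(SiMe3)2, THF, −78 → 0 °C; then 18, −78 °C → rt
Reagents that add atoms: none
Why: Wittig olefination with the semi-stabilised allylic ylide joins C1' to C2' and keeps the 3E,7E geometry of the farnesyl unit; the geometry of the new disubstituted alkene does not matter because it is saturated next, and the hindered amide base, used in deficit to the salt, should spare the ester and the O–O bond.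

Step 15
Reactants: 23 methyl (2S)-2-[(3S,6R)-6-methyl-6-[(3E,7E)-4,8,12-trimethyltrideca-1,3,7,11-tetraen-1-yl]-1,2-dioxan-3-yl]propanoate
Product: 24 methyl (2S)-2-[(3S,6S)-6-methyl-6-[(3E,7E)-4,8,12-trimethyltrideca-3,7,11-trien-1-yl]-1,2-dioxan-3-yl]propanoate
Conditions: KO2CN=NCO2K (portionwise), AcOH, MeOH/CH2Cl2, 0 °C → rt; stopped when the diene is consumed
Reagents that add atoms: none
Why: Diimide reduction (concerted syn transfer of two hydrogens) should favour the less substituted, conjugated 1,2-disubstituted alkene over the three trisubstituted alkenes and does not cleave O–O bonds, in contrast to catalytic hydrogenation.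

Step 16
Reactants: 24 methyl (2S)-2-[(3S,6S)-6-methyl-6-[(3E,7E)-4,8,12-trimethyltrideca-3,7,11-trien-1-yl]-1,2-dioxan-3-yl]propanoate
Product: 25 (2S)-2-[(3S,6S)-6-methyl-6-[(3E,7E)-4,8,12-trimethyltrideca-3,7,11-trien-1-yl]-1,2-dioxan-3-yl]propanoic acid
Conditions: LiOH·H2O, THF/MeOH/H2O, 0 °C; then 1 M HCl to pH 3, 0 °C
Reagents that add atoms: lithium hydroxide, [Li+].[OH-]
Why: Saponification (acyl substitution by hydroxide) at 0 °C is expected to be faster than enolisation of the ester, so the α-stereocentre and the β-peroxy linkage should survive, and cold acidification releases the acid.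

**Compound list**

1 | (S)-2-methylglycidol = [(2S)-2-methyloxiran-2-yl]methanol | OC[C@@]1(C)CO1 | starting material
2 | [(2R)-2-methyloxiran-2-yl]methyl trifluoromethanesulfonate | FC(F)(F)S(=O)(=O)OC[C@@]1(C)CO1 | intermediate
3 | allylmagnesium bromide | C=CC[Mg]Br | starting material
4 | (2S)-2-(but-3-en-1-yl)-2-methyloxirane | C=CCC[C@@]1(C)CO1 | intermediate
5 | 3-[(2S)-2-methyloxiran-2-yl]propanal | O=CCC[C@@]1(C)CO1 | intermediate
6 | (Z)-but-2-ene | C/C=C\C | starting material
7 | (Z)-but-2-en-1-yldiisopinocampheylborane (Ipc groups from (+)-α-pinene; not isolated) | C/C=C\CB([C@H]1[C@H](C)[C@H]2C[C@@H](C1)C2(C)C)[C@H]1[C@H](C)[C@H]2C[C@@H](C1)C2(C)C | intermediate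
8 | (3R,4R)-4-methyl-1-[(2S)-2-methyloxiran-2-yl]hex-5-en-3-ol | O1C[C@]1(C)CC[C@H]([C@H](C)C=C)O | intermediate
9 | (3R,4R)-4-methyl-1-[(2S)-2-methyloxiran-2-yl]hex-5-en-3-yl methanesulfonate | O1C[C@]1(C)CC[C@H]([C@H](C)C=C)OS(C)(=O)=O | intermediate
10 | 2,3-dimethylbut-2-ene | CC(C)=C(C)C | starting material
11 | 2-methoxyprop-2-yl hydroperoxide (2-hydroperoxy-2-methoxypropane) | COC(C)(C)OO | intermediate
12 | (2S)-2-[(3S,4R)-3-[(2-methoxypropan-2-yl)peroxy]-4-methylhex-5-en-1-yl]-2-methyloxirane | O1C[C@]1(C)CC[C@@H]([C@H](C)C=C)OOC(C)(C)OC | intermediate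
13 | (2S)-2-[(3S,4R)-3-hydroperoxy-4-methylhex-5-en-1-yl]-2-methyloxirane (not isolated) | O1C[C@]1(C)CC[C@@H]([C@H](C)C=C)OO | intermediate
14 | [(3R,6S)-6-[(2R)-but-3-en-2-yl]-3-methyl-1,2-dioxan-3-yl]methanol | OC[C@@]1(C)CC[C@@H]([C@H](C)C=C)OO1 | intermediate
15 | (2S)-2-[(3S,6R)-6-(hydroxymethyl)-6-methyl-1,2-dioxan-3-yl]propanal (not isolated) | OC[C@@]1(C)CC[C@@H]([C@H](C)C=O)OO1 | intermediate
16 | (2S)-2-[(3S,6R)-6-(hydroxymethyl)-6-methyl-1,2-dioxan-3-yl]propanoic acid | OC[C@@]1(C)CC[C@@H]([C@H](C)C(=O)O)OO1 | intermediate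
17 | methyl (2S)-2-[(3S,6R)-6-(hydroxymethyl)-6-methyl-1,2-dioxan-3-yl]propanoate | OC[C@@]1(C)CC[C@@H]([C@H](C)C(=O)OC)OO1 | intermediate
18 | methyl (2S)-2-[(3S,6R)-6-formyl-6-methyl-1,2-dioxan-3-yl]propanoate | O=C[C@@]1(C)CC[C@@H]([C@H](C)C(=O)OC)OO1 | intermediate
19 | (2E,6E)-farnesol | CC(C)=CCC/C(C)=C/CC/C(C)=C/CO | starting material
20 | (2E,6E)-1-bromo-3,7,11-trimethyldodeca-2,6,10-triene | CC(C)=CCC/C(C)=C/CC/C(C)=C/CBr | intermediate
21 | [(2E,6E)-3,7,11-trimethyldodeca-2,6,10-trien-1-yl]triphenylphosphonium bromide | CC(C)=CCC/C(C)=C/CC/C(C)=C/C[P+](c1ccccc1)(c1ccccc1)c1ccccc1.[Br-] | intermediate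
22 | [(2E,6E)-3,7,11-trimethyldodeca-2,6,10-trien-1-ylidene]triphenylphosphorane (not isolated) | CC(C)=CCC/C(C)=C/CC/C(C)=C/C=P(c1ccccc1)(c1ccccc1)c1ccccc1 | intermediate
23 | methyl (2S)-2-[(3S,6R)-6-methyl-6-[(3E,7E)-4,8,12-trimethyltrideca-1,3,7,11-tetraen-1-yl]-1,2-dioxan-3-yl]propanoate (1E/1Z mixture) | CC(C)=CCC/C(C)=C/CC/C(C)=C/C=C[C@@]1(C)CC[C@@H]([C@H](C)C(=O)OC)OO1 | intermediate
24 | methyl (2S)-2-[(3S,6S)-6-methyl-6-[(3E,7E)-4,8,12-trimethyltrideca-3,7,11-trien-1-yl]-1,2-dioxan-3-yl]propanoate | CC(C)=CCC/C(C)=C/CC/C(C)=C/CC[C@@]1(C)CC[C@@H]([C@H](C)C(=O)OC)OO1 | intermediate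
25 | (2S)-2-[(3S,6S)-6-methyl-6-[(3E,7E)-4,8,12-trimethyltrideca-3,7,11-trien-1-yl]-1,2-dioxan-3-yl]propanoic acid (CNP0179915.1) | CC(C)=CCC/C(C)=C/CC/C(C)=C/CC[C@@]1(C)CC[C@@H]([C@H](C)C(=O)O)OO1 | target

**Step count**

Total step count: 16.
Longest linear sequence: 13 steps (steps 1–5, 7–11 and 14–16, from 1 to 25). Step 6 and steps 12–13 are side branches.

**Steps most likely to fail, with fallbacks**

Step 7 (peroxide transfer to the secondary mesylate). The peroxide anion may act as a base: the β-hydrogen at C4 is allylic, so E2 elimination towards the conjugated diene can outrun substitution at this β-branched centre, and the anion may also open the oxirane at its CH2 carbon. Fallback: the two C–O bonds of the peroxide are made in the opposite order, so that substitution at C3 becomes intramolecular. It sets out from mesylate 9. Ethereal H2O2 with catalytic H3PMo12O40 in Et2O opens the oxirane at its tertiary carbon with inversion to give (3R,4R,7R)-7-hydroperoxy-8-hydroxy-3,7-dimethyloct-1-en-4-yl methanesulfonate F1. KOtBu (one equivalent) and 18-crown-6 in THF at 0 °C should then close the ring by 6-exo-tet displacement of the mesylate with inversion at C3. The route is rejoined at 14, with the same configuration at C3 and C6 as in the main line.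

Step 8 (key ring closure). The protonated oxirane may ionise to an open tertiary cation, which would erode the configuration at C6; it may also be captured by methanol or undergo Meinwald rearrangement to an aldehyde before the hydroperoxide is free. Fallback: the ring is closed at C3 by conjugate addition instead of at C6 by substitution. It sets out from aldehyde 5. Wittig reaction with the stabilised ylide methyl 2-(triphenylphosphoranylidene)propanoate in CH2Cl2 gives methyl (2E)-2-methyl-5-[(2S)-2-methyloxiran-2-yl]pent-2-enoate F2. Perhydrolysis of the oxirane at the tertiary carbon (ethereal H2O2, catalytic H3PMo12O40, inversion) gives methyl (2E,6R)-6-hydroperoxy-7-hydroxy-2,6-dimethylhept-2-enoate F3. Et2NH in CF3CH2OH then effects the 6-exo-trig intramolecular peroxy-Michael addition, and the route is rejoined at hydroxy ester 17. This closure is not expected to control C3 or the propanoate C2, so 17 would have to be separated from its diastereomers; C6 stays fixed by the oxirane.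

Step 15 (diimide reduction). Discrimination between the disubstituted alkene, which sits next to the quaternary C6, and the three trisubstituted alkenes may be incomplete, leading to over-reduced chain or leftover diene that is hard to separate. Fallback: the C1'–C2' unit is introduced already saturated by a B-alkyl Suzuki–Miyaura coupling, so no alkene has to be reduced. It sets out from aldehyde 18.
- Peroxide fragment: methylenation (Ph3PCH3Br, NaN(SiMe3)2, THF) gives methyl (2S)-2-[(3S,6R)-6-ethenyl-6-methyl-1,2-dioxan-3-yl]propanoate F4. Hydroboration with 9-BBN in THF gives the primary alkylborane methyl (2S)-2-[(3S,6S)-6-[2-(9-borabicyclo[3.3.1]nonan-9-yl)ethyl]-6-methyl-1,2-dioxan-3-yl]propanoate F5, used in solution.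
- Coupling partner, from commercial geranyl bromide: alkylation of lithiated 1-(trimethylsilyl)propyne gives [(5E)-6,10-dimethylundeca-5,9-dien-1-yn-1-yl]trimethylsilane F6. K2CO3 in methanol gives (5E)-6,10-dimethylundeca-5,9-dien-1-yne F7. Zirconium-catalysed carboalumination (AlMe3, Cp2ZrCl2, CH2Cl2) followed by I2 gives (1E,5E)-1-iodo-2,6,10-trimethylundeca-1,5,9-triene F8.
- Coupling of F5 with F8 (PdCl2(dppf), AsPh3, Cs2CO3, DMF/THF/H2O, rt) rejoins the route at ester 24.

**Further compounds**

F1 | step 7 | (3R,4R,7R)-7-hydroperoxy-8-hydroxy-3,7-dimethyloct-1-en-4-yl methanesulfonate | OC[C@](C)(OO)CC[C@H]([C@H](C)C=C)OS(C)(=O)=O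
F2 | step 8 | methyl (2E)-2-methyl-5-[(2S)-2-methyloxiran-2-yl]pent-2-enoate | COC(=O)/C(C)=C/CC[C@@]1(C)CO1
F3 | step 8 | methyl (2E,6R)-6-hydroperoxy-7-hydroxy-2,6-dimethylhept-2-enoate | COC(=O)/C(C)=C/CC[C@@](C)(OO)CO
F4 | step 15 | methyl (2S)-2-[(3S,6R)-6-ethenyl-6-methyl-1,2-dioxan-3-yl]propanoate | C=C[C@@]1(C)CC[C@@H]([C@H](C)C(=O)OC)OO1
F5 | step 15 | methyl (2S)-2-[(3S,6S)-6-[2-(9-borabicyclo[3.3.1]nonan-9-yl)ethyl]-6-methyl-1,2-dioxan-3-yl]propanoate | B1(C2CCCC1CCC2)CC[C@@]1(C)CC[C@@H]([C@H](C)C(=O)OC)OO1
F6 | step 15 | [(5E)-6,10-dimethylundeca-5,9-dien-1-yn-1-yl]trimethylsilane | CC(C)=CCC/C(C)=C/CCC#C[Si](C)(C)C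
F7 | step 15 | (5E)-6,10-dimethylundeca-5,9-dien-1-yne | CC(C)=CCC/C(C)=C/CCC#C
F8 | step 15 | (1E,5E)-1-iodo-2,6,10-trimethylundeca-1,5,9-triene | CC(C)=CCC/C(C)=C/CC/C(C)=C/I
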